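The single-handed catalyst turns left-handed substrate into left-handed product while the two substrates also interconvert, and the flask carries dusk's partner on half of dusk's precatalyst.

| flask | left-handed substrate | right-handed substrate | partner | precatalyst | remark | time |
|---|---|---|---|---|---|---|
| midnight | 0.11 M | 0.11 M | 1.2 equiv (fed, over 2.0 min) | 5 mol% | run made earlier |  |
| dawn | 0.11 M | 0.11 M | 1.9 equiv (fed, over 2.0 min) | 5 mol% | run made earlier |  |
| dusk | 0.11 M | 0.11 M | 2.5 equiv (fed, over 2.0 min) | 10 mol% | run made earlier |  |
| flask | 0.11 M | 0.11 M | 2.50 equiv (fed, over 2.0 min) | 5 mol% |  | 2.0 min |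

- midnight (time / min: left-handed substrate / %, right-handed substrate / %, left-handed product / %): 0.333: 50.1, 49.3, 0.4; 0.667: 49.0, 49.6, 0.7; 1.00: 49.4, 51.0, 0.4; 1.33: 48.8, 49.8, 1.1; 1.50: 48.2, 49.8, 1.5; 2.00: 47.0, 49.5, 4.0; 2.50: 45.5, 49.2, 6.0
- dawn (time / min: left-handed substrate / %, right-handed substrate / %, left-handed product / %): 0.200: 50.5, 48.6, 0; 0.333: 50.3, 50.5, 0.1; 0.417: 50.1, 49.8, 0; 0.667: 49.7, 50.1, 0.8; 1.00: 48.4, 50.6, 0.7; 1.50: 46.3, 50.7, 2.8; 2.50: 43.1, 47.3, 8.9
- dusk (time / min: left-handed substrate / %, right-handed substrate / %, left-handed product / %): 0.200: 50.1, 50.6, 0; 0.667: 49.3, 49.2, 0.3; 1.00: 48.3, 50.3, 2.0; 1.50: 44.2, 50.5, 7.4; 2.50: 36.1, 47.2, 17.8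

(scatter of a reading: 0.5 percentage points)

- catalyst is single-handed; left-handed substrate and right-handed substrate are mirror images of each other, charged as a racemate, each of them at the stated concentration
- what was read earlier has a scatter of 0.5 percentage points, one standard deviation
- steps under discussion: partner + catalyst + left-handed substrate -> catalyst + left-handed product; partner + catalyst + right-handed substrate -> catalyst + right-handed product; left-handed substrate <-> right-handed substrate; partner + precatalyst -> catalyst + spent reagent; 2 catalyst <-> resting dimer
- an excess is below zero if the other one leads

* part of the left-handed substrate and right-handed substrate charged together that has reacted at 2.0 min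
* excess of left-handed product over right-handed product in the product at 2.0 min
* excess of right-handed substrate over left-handed substrate among what is left of the two at 2.0 min

Start with the conversion, c. Between 1.50 min and 2.50 min the dusk run's left-handed product averages 12.6%, which can stand in for dusk at 2.0 min. You might simply halve that, but set dusk beside dawn at 2.50 min. The product ratio is 2.00, and dividing out the partner ratio of 1.32 leaves 1.52 for twice the loading. Proportion would give 2.00 and a square root 1.41, the mark of catalyst held mostly as resting dimer, its resting state. So I take the root, and c comes to 8.91%. Dusk's substrates and left-handed product sum to 101.1% at 2.50 min, so any right-handed product there is lost in the scatter of 0.5 percentage points per reading, and I expect a high eP that these readings cannot place more finely.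

Now eS. If each lost left-handed substrate simply widened the gap, eS would be 9.78%. But dusk's gap at 2.50 min is 11 points against 17.8% of product, and its right-handed substrate reads 47.2%, which I take as interconversion closing the gap. Compute that correction alone: dusk's two readings give 0.690, the kept share φ, the substrate gap per unit of conversion. Can a weaker flask borrow it? Exchange shrinks a gap in proportion to its size, so the share should survive a smaller product. At 2.50 min midnight, with a third of dusk's product, reads 0.617, like dusk's 0.624, though dawn reads 0.472, so the readings place the share only loosely. Then eS = φc/(1−c) = 6.75%.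

The forecast, a shade apart from my figures, says 8.8%, 94% and 7%, reasoning “the order in catalyst is about one half, consistent with a resting dimer”. The flask gives c 8.67%, eP 97.8% and eS 6.41%.

    partner + catalyst + left-handed substrate → catalyst + left-handed product (k = 6.40 L² mol⁻² s⁻¹)
    partner + catalyst + right-handed substrate → catalyst + right-handed product (k = 0.0660 L² mol⁻² s⁻¹)
    left-handed substrate ⇌ right-handed substrate (k = 0.00580 s⁻¹)
    partner + precatalyst → catalyst + spent reagent (k = 0.310 L mol⁻¹ s⁻¹)
    2 catalyst ⇌ resting dimer, settled at all times (K = 330 L mol⁻¹)

At 1.48 min in the flask, left-handed substrate goes to product at 0.44 of the rate at which it crosses to right-handed substrate, forward step alone, so the crossing is faster than the product step. With φ at 0.690, the flask's conversion gives eS 6.55% against 6.41%, and a neighbouring flask on 3 mol% of precatalyst gives from its conversion of 6.49% an eS of 4.79% against 4.72%.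

All runs are calculated for substances that don't exist.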